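**Retrosynthetic overview**
1. Target ⇐ 10-membered C2-ketone/C5-alcohol; the bridging tetrahydrofuran hemiketal closes by itself and is the last ring formed.
2. 10-membered carbocycle ⇐ intramolecular CrCl2 (Nozaki–Hiyama–Kishi) allylation forming C2–C3; the carbinol is then oxidised, so its configuration does not matter.
3. C7–C8 bond, the α-methylene lactone and the C7/C8 stereocentres ⇐ intermolecular Zn Barbier allylation of a β,γ-unsaturated aldehyde (C8, C9, C10, C14, C1, C2) by a 3-(bromomethyl)butenolide (C3–C7, C11–C13, C15).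
4. Butenolide ⇐ acrylate ring-closing metathesis; C5/C6 syn-diol ⇐ Brown (Z)-γ-alkoxyallylboration of 2-(silyloxymethyl)acrolein.
5. Ring order: butenolide (becomes the γ-lactone), then the 10-membered ring, then the hemiketal ring.

Assumption: germacrane numbering is used (C12 lactone on O6, tiglate on O8, hemiketal carbon C2, ether O5–C2); TBS = tert-butyldimethylsilyl, PMB = 4-methoxybenzyl, MOM = methoxymethyl, Ipc = isopinocampheyl; the C2 configuration is dictated by C5 because only the cis-bridged hemiketal can form.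

**Step 1**
Reactants: 1 2-methylenepropane-1,3-diol
Product: 2 2-{[(tert-butyldimethylsilyl)oxy]methyl}prop-2-en-1-ol
Conditions: NaH (1.0 equiv), THF, 0 °C; then TBSCl, 0 °C to rt
Reagents that add atoms: tert-butyldimethylsilyl chloride CC(C)(C)[Si](C)(C)Cl
Why: O-silylation of the monosodium alkoxide of a symmetric diol gives the mono-ether cleanly because only one alkoxide is present; no stereocentre.

**Step 2**
Reactants: 2 2-{[(tert-butyldimethylsilyl)oxy]methyl}prop-2-en-1-ol
Product: 3 2-{[(tert-butyldimethylsilyl)oxy]methyl}prop-2-enal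
Conditions: MnO2 (activated, excess), CH2Cl2, rt
Reagents that add atoms: none
Why: MnO2 oxidation of a primary allylic alcohol stops cleanly at the enal.

**Step 3**
Reactants: 4 allyl alcohol
Product: 5 3-(methoxymethoxy)prop-1-ene (allyl MOM ether)
Conditions: MOMCl, i-Pr2NEt, CH2Cl2, 0 °C to rt
Reagents that add atoms: chloromethyl methyl ether COCCl
Why: Standard O-alkylation of an alcohol by an α-chloro ether (acetal formation).

**Step 4**
Reactants: 5 3-(methoxymethoxy)prop-1-ene; 3 2-{[(tert-butyldimethylsilyl)oxy]methyl}prop-2-enal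
Product: 8 (3S,4S)-2-{[(tert-butyldimethylsilyl)oxy]methyl}-4-(methoxymethoxy)hexa-1,5-dien-3-ol, via lithiated allyl ether 6 (not isolated), via alkoxyallylborane 7 (not isolated)
Conditions: sec-BuLi, THF, −78 °C; (+)-Ipc2BOMe (from (−)-α-pinene), −78 °C; BF3·OEt2; then 3, −78 °C; NaOH, H2O2, 0 °C to rt
Reagents that add atoms: none
Why: Brown (Z)-γ-alkoxyallylboration (carbonyl allylation) through a chair Zimmerman–Traxler transition state gives the syn 1,2-diol mono-ether, and the Ipc groups from (−)-α-pinene direct Re-face attack, setting C5 (S) and C6 (S).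

**Step 5**
Reactants: 8 (3S,4S)-2-{[(tert-butyldimethylsilyl)oxy]methyl}-4-(methoxymethoxy)hexa-1,5-dien-3-ol
Product: 9 (3S,4S)-3-[(tert-butyldimethylsilyl)oxy]-2-{[(tert-butyldimethylsilyl)oxy]methyl}-4-(methoxymethoxy)hexa-1,5-diene
Conditions: TBSOTf, 2,6-lutidine, CH2Cl2, −78 to 0 °C
Reagents that add atoms: tert-butyldimethylsilyl triflate CC(C)(C)[Si](C)(C)OS(=O)(=O)C(F)(F)F
Why: Silyl triflate silylation protects the hindered secondary C5 alcohol without touching the stereocentres.

**Step 6**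
Reactants: 9 (3S,4S)-3-[(tert-butyldimethylsilyl)oxy]-2-{[(tert-butyldimethylsilyl)oxy]methyl}-4-(methoxymethoxy)hexa-1,5-diene
Product: 10 (3S,4S)-4-[(tert-butyldimethylsilyl)oxy]-5-{[(tert-butyldimethylsilyl)oxy]methyl}hexa-1,5-dien-3-ol
Conditions: Me2BBr, CH2Cl2, −78 °C; then THF/sat. aq NaHCO3
Reagents that add atoms: none
Why: Guindon acetal cleavage removes the MOM ether at −78 °C by bromide attack on the acetal carbon, leaving silyl ethers and the C6 configuration intact.

**Step 7**
Reactants: 10 (3S,4S)-4-[(tert-butyldimethylsilyl)oxy]-5-{[(tert-butyldimethylsilyl)oxy]methyl}hexa-1,5-dien-3-ol; 11 2-(bromomethyl)acrylic acid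
Product: 12 (3S,4S)-4-[(tert-butyldimethylsilyl)oxy]-5-{[(tert-butyldimethylsilyl)oxy]methyl}hexa-1,5-dien-3-yl 2-(bromomethyl)prop-2-enoate
Conditions: DCC, DMAP (5 mol %), CH2Cl2, 0 °C to rt
Reagents that add atoms: none
Why: Steglich esterification acylates the free C6 alcohol with retention, the low DMAP loading and temperature limiting attack on the allylic bromide.

**Step 8**
Reactants: 12 (3S,4S)-4-[(tert-butyldimethylsilyl)oxy]-5-{[(tert-butyldimethylsilyl)oxy]methyl}hexa-1,5-dien-3-yl 2-(bromomethyl)prop-2-enoate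
Product: 13 (5S)-3-(bromomethyl)-5-[(1S)-1-[(TBS)oxy]-2-{[(TBS)oxy]methyl}prop-2-en-1-yl]furan-2(5H)-one
Conditions: second-generation Grubbs catalyst RuCl2(H2IMes)(PCy3)(=CHPh) (10 mol %), toluene, 80 °C
Reagents that add atoms: none
Why: Ring-closing metathesis between the vinyl group and the acrylate is the only closure that gives an unstrained five-membered ring, the third alkene being 1,1-disubstituted and badly placed.

**Step 9**
Reactants: 14 3-methylbut-3-en-1-ol (isoprenol); 15 paraformaldehyde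
Product: 17 3-methylenepentane-1,5-diol, via dilithio isoprenol 16 (not isolated)
Conditions: n-BuLi (2.2 equiv), TMEDA, Et2O/hexane, 0 °C to rt; then (CH2O)n, −78 °C to rt; H2O
Reagents that add atoms: none
Why: Alkoxide-directed allylic metalation of the methyl group followed by addition to formaldehyde gives the symmetric diol in one operation.

**Step 10**
Reactants: 17 3-methylenepentane-1,5-diol
Product: 18 5-[(4-methoxybenzyl)oxy]-3-methylenepentan-1-ol
Conditions: NaH (1.0 equiv), THF/DMF, 0 °C; PMBCl, Bu4NI (cat.), rt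
Reagents that add atoms: 4-methoxybenzyl chloride COc1ccc(CCl)cc1
Why: Williamson mono-etherification of the symmetric diol with one equivalent of base; unreacted diol is recovered and recycled.

**Step 11**
Reactants: 18 5-[(4-methoxybenzyl)oxy]-3-methylenepentan-1-ol
Product: 19 5-[(4-methoxybenzyl)oxy]-3-methylenepentanal
Conditions: Dess–Martin periodinane, pyridine, CH2Cl2, 0 °C; used crude at once
Reagents that add atoms: none
Why: Buffered Dess–Martin oxidation gives the β,γ-unsaturated aldehyde under near-neutral conditions, which prevents migration of the alkene into conjugation.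

**Step 12**
Reactants: 13 (5S)-3-(bromomethyl)-5-[(1S)-1-[(TBS)oxy]-2-{[(TBS)oxy]methyl}prop-2-en-1-yl]furan-2(5H)-one; 19 5-[(4-methoxybenzyl)oxy]-3-methylenepentanal
Product: 21 (4R,5S)-4-[(1S)-1-hydroxy-5-[(4-methoxybenzyl)oxy]-3-methylenepentyl]-5-[(1S)-1-[(TBS)oxy]-2-{[(TBS)oxy]methyl}prop-2-en-1-yl]-3-methylenedihydrofuran-2(3H)-one, via allylzinc bromide 20 (not isolated)
Conditions: Zn dust (activated), THF/sat. aq NH4Cl, 0 °C to rt
Reagents that add atoms: none
Why: Barbier carbonyl allylation in which the ring-locked allylzinc attacks the aldehyde through its butenolide β-carbon (C7) anti to the C6 side chain in a chair transition state, which gives the trans lactone (C7 R), the C8 (S) carbinol and the exocyclic methylene together.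

**Step 13**
Reactants: 21 Barbier adduct; 22 tigloyl chloride ((E)-2-methylbut-2-enoyl chloride)
Product: 23 tiglate of 21 at the C8 (S) hydroxyl
Conditions: pyridine, DMAP (cat.), CH2Cl2, 0 °C to rt
Reagents that add atoms: none
Why: DMAP-catalysed acylation of the only free hydroxyl; the (E)-tiglate is the stable geometry and pyridine is too weak a base to deconjugate it.

**Step 14**
Reactants: 23 C8 tiglate
Product: 24 primary allylic alcohol (C3–OH free; C5–OTBS and C2–OPMB kept)
Conditions: HF·pyridine, pyridine, THF, 0 °C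
Reagents that add atoms: none
Why: Buffered fluoride desilylation removes the unhindered primary allylic TBS ether much faster than the hindered secondary one at C5.

**Step 15**
Reactants: 24 primary allylic alcohol
Product: 26 allylic bromide (CH2Br on C4), via allylic mesylate 25 (not isolated)
Conditions: MsCl, Et3N, CH2Cl2, −20 °C; then LiBr, THF, 0 °C to rt
Reagents that add atoms: lithium bromide [Li+].[Br-]; methanesulfonyl chloride CS(=O)(=O)Cl (its atoms stay only in 25)
Why: Mesylation followed by SN2 displacement with bromide converts the allylic alcohol under mild, non-acidic conditions that spare the lactone, esters and silyl ether.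

**Step 16**
Reactants: 26 allylic bromide PMB ether
Product: 27 bromo alcohol (C2–OH free)
Conditions: DDQ, CH2Cl2/pH 7 buffer, 0 °C
Reagents that add atoms: none
Why: Oxidative PMB cleavage by DDQ is selective for the electron-rich benzyl ether and leaves the alkenes, the bromide and the TBS ether untouched.

**Step 17**
Reactants: 27 bromo alcohol
Product: 28 bromo aldehyde (C2 aldehyde, C3 allylic bromide)
Conditions: Dess–Martin periodinane, pyridine, CH2Cl2, 0 °C; used at once
Reagents that add atoms: none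
Why: Buffered Dess–Martin oxidation gives the sensitive β,γ-unsaturated aldehyde without isomerisation.

**Step 18**
Reactants: 28 bromo aldehyde
Product: 30 (5S,6S,7R,8S)-5-[(TBS)oxy]-2-hydroxy-8-(tigloyloxy)germacra-4(15),10(14),11(13)-trien-12,6-olide (both C2 epimers), via allylchromium dichloride 29 (not isolated)
Conditions: CrCl2 (8 equiv), THF, rt, syringe-pump addition to 0.002 M; H2O
Reagents that add atoms: none
Why: Intramolecular Nozaki–Hiyama–Kishi allylation is chemoselective for the aldehyde, both allyl termini are CH2 so either gives the same C2–C3 bonded 10-membered ring, and the C2 epimers converge in the next step.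

**Step 19**
Reactants: 30 macrocyclic homoallylic alcohol
Product: 31 (5S,6S,7R,8S)-5-[(TBS)oxy]-2-oxo-8-(tigloyloxy)germacra-4(15),10(14),11(13)-trien-12,6-olide
Conditions: Dess–Martin periodinane, pyridine, CH2Cl2, 0 °C
Reagents that add atoms: none
Why: Buffered Dess–Martin oxidation turns both carbinol epimers into the one ketone without moving the two flanking exocyclic alkenes into conjugation.

**Step 20**
Reactants: 31 macrocyclic ketone
Product: 33 (2S,5S,6S,7R,8S)-2-hydroxy-2,5-epoxy-8-(tigloyloxy)germacra-4(15),10(14),11(13)-trien-12,6-olide (CNP0307443.2), via hydroxy ketone 32 (not isolated)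
Conditions: HF·pyridine, pyridine, THF, 0 °C to rt
Reagents that add atoms: none
Why: Desilylation frees the C5 hydroxyl, which adds across the ring to the C2 ketone (hemiketalisation), and only the cis-bridged tetrahydrofuran can form, which fixes C2 as S.

**Compound list**
1 | 2-methylenepropane-1,3-diol | C=C(CO)CO | starting material
2 | 2-{[(tert-butyldimethylsilyl)oxy]methyl}prop-2-en-1-ol | C=C(CO)CO[Si](C)(C)C(C)(C)C | intermediate
3 | 2-{[(tert-butyldimethylsilyl)oxy]methyl}prop-2-enal | C=C(C=O)CO[Si](C)(C)C(C)(C)C | intermediate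
4 | allyl alcohol | C=CCO | starting material
5 | 3-(methoxymethoxy)prop-1-ene | C=CCOCOC | intermediate
6 | (Z)-3-(methoxymethoxy)allyllithium | [Li]C/C=C\OCOC | intermediate
7 | (Z)-[3-(methoxymethoxy)allyl]diisopinocampheylborane (Ipc from (−)-α-pinene) | COCO/C=C\CB([C@H]1C[C@H]2C[C@@H]([C@@H]1C)C2(C)C)[C@H]1C[C@H]2C[C@@H]([C@@H]1C)C2(C)C | intermediate
8 | (3S,4S)-2-{[(TBS)oxy]methyl}-4-(methoxymethoxy)hexa-1,5-dien-3-ol | C=C[C@H](OCOC)[C@@H](O)C(=C)CO[Si](C)(C)C(C)(C)C | intermediate
9 | (3S,4S)-3-[(TBS)oxy]-2-{[(TBS)oxy]methyl}-4-(methoxymethoxy)hexa-1,5-diene | C=C[C@H](OCOC)[C@@H](O[Si](C)(C)C(C)(C)C)C(=C)CO[Si](C)(C)C(C)(C)C | intermediate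
10 | (3S,4S)-4-[(TBS)oxy]-5-{[(TBS)oxy]methyl}hexa-1,5-dien-3-ol | C=C[C@H](O)[C@@H](O[Si](C)(C)C(C)(C)C)C(=C)CO[Si](C)(C)C(C)(C)C | intermediate
11 | 2-(bromomethyl)acrylic acid | C=C(CBr)C(=O)O | starting material
12 | (3S,4S)-4-[(TBS)oxy]-5-{[(TBS)oxy]methyl}hexa-1,5-dien-3-yl 2-(bromomethyl)prop-2-enoate | C=C[C@H](OC(=O)C(=C)CBr)[C@@H](O[Si](C)(C)C(C)(C)C)C(=C)CO[Si](C)(C)C(C)(C)C | intermediate
13 | (5S)-3-(bromomethyl)-5-[(1S)-1-[(TBS)oxy]-2-{[(TBS)oxy]methyl}prop-2-en-1-yl]furan-2(5H)-one | O=C1O[C@@H](C=C1CBr)[C@@H](O[Si](C)(C)C(C)(C)C)C(=C)CO[Si](C)(C)C(C)(C)C | intermediate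
14 | 3-methylbut-3-en-1-ol (isoprenol) | CC(=C)CCO | starting material
15 | paraformaldehyde (formaldehyde unit) | C=O | starting material
16 | dilithiated isoprenol (O-lithio, allylic C-lithio) | [Li]CC(=C)CCO[Li] | intermediate
17 | 3-methylenepentane-1,5-diol | C=C(CCO)CCO | intermediate
18 | 5-[(4-methoxybenzyl)oxy]-3-methylenepentan-1-ol | C=C(CCO)CCOCc1ccc(OC)cc1 | intermediate
19 | 5-[(4-methoxybenzyl)oxy]-3-methylenepentanal | C=C(CC=O)CCOCc1ccc(OC)cc1 | intermediate
20 | allylzinc bromide from 13 (ZnBr in place of Br) | O=C1O[C@@H](C=C1C[Zn]Br)[C@@H](O[Si](C)(C)C(C)(C)C)C(=C)CO[Si](C)(C)C(C)(C)C | intermediate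
21 | (4R,5S)-4-[(1S)-1-hydroxy-5-[(4-methoxybenzyl)oxy]-3-methylenepentyl]-5-[(1S)-1-[(TBS)oxy]-2-{[(TBS)oxy]methyl}prop-2-en-1-yl]-3-methylenedihydrofuran-2(3H)-one | C=C(CCOCc1ccc(OC)cc1)C[C@H](O)[C@H]1C(=C)C(=O)O[C@@H]1[C@@H](O[Si](C)(C)C(C)(C)C)C(=C)CO[Si](C)(C)C(C)(C)C | intermediate
22 | tigloyl chloride, (E)-2-methylbut-2-enoyl chloride | C/C=C(\C)C(Cl)=O | starting material
23 | C8 (S) tiglate of 21 | C=C(CCOCc1ccc(OC)cc1)C[C@H](OC(=O)/C(C)=C/C)[C@H]1C(=C)C(=O)O[C@@H]1[C@@H](O[Si](C)(C)C(C)(C)C)C(=C)CO[Si](C)(C)C(C)(C)C | intermediate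
24 | primary allylic alcohol (23 without the primary TBS group) | C=C(CCOCc1ccc(OC)cc1)C[C@H](OC(=O)/C(C)=C/C)[C@H]1C(=C)C(=O)O[C@@H]1[C@@H](O[Si](C)(C)C(C)(C)C)C(=C)CO | intermediate
25 | allylic mesylate of 24 | C=C(CCOCc1ccc(OC)cc1)C[C@H](OC(=O)/C(C)=C/C)[C@H]1C(=C)C(=O)O[C@@H]1[C@@H](O[Si](C)(C)C(C)(C)C)C(=C)COS(C)(=O)=O | intermediate
26 | allylic bromide (CH2Br in place of CH2OH of 24) | C=C(CCOCc1ccc(OC)cc1)C[C@H](OC(=O)/C(C)=C/C)[C@H]1C(=C)C(=O)O[C@@H]1[C@@H](O[Si](C)(C)C(C)(C)C)C(=C)CBr | intermediate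
27 | bromo alcohol (26 without PMB) | C=C(CCO)C[C@H](OC(=O)/C(C)=C/C)[C@H]1C(=C)C(=O)O[C@@H]1[C@@H](O[Si](C)(C)C(C)(C)C)C(=C)CBr | intermediate
28 | bromo aldehyde (C2 aldehyde of 27) | C=C(CC=O)C[C@H](OC(=O)/C(C)=C/C)[C@H]1C(=C)C(=O)O[C@@H]1[C@@H](O[Si](C)(C)C(C)(C)C)C(=C)CBr | intermediate
29 | allylchromium dichloride from 28 (trivalent chromium) | C=C(CC=O)C[C@H](OC(=O)/C(C)=C/C)[C@H]1C(=C)C(=O)O[C@@H]1[C@@H](O[Si](C)(C)C(C)(C)C)C(=C)C[Cr](Cl)Cl | intermediate
30 | (5S,6S,7R,8S)-5-[(TBS)oxy]-2-hydroxy-8-(tigloyloxy)germacra-4(15),10(14),11(13)-trien-12,6-olide, C2 epimer mixture | C=C1C[C@H](OC(=O)/C(C)=C/C)[C@H]2C(=C)C(=O)O[C@@H]2[C@@H](O[Si](C)(C)C(C)(C)C)C(=C)CC(O)C1 | intermediate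
31 | (5S,6S,7R,8S)-5-[(TBS)oxy]-2-oxo-8-(tigloyloxy)germacra-4(15),10(14),11(13)-trien-12,6-olide | C=C1C[C@H](OC(=O)/C(C)=C/C)[C@H]2C(=C)C(=O)O[C@@H]2[C@@H](O[Si](C)(C)C(C)(C)C)C(=C)CC(=O)C1 | intermediate
32 | (5S,6S,7R,8S)-5-hydroxy-2-oxo-8-(tigloyloxy)germacra-4(15),10(14),11(13)-trien-12,6-olide | C=C1C[C@H](OC(=O)/C(C)=C/C)[C@H]2C(=C)C(=O)O[C@@H]2[C@@H](O)C(=C)CC(=O)C1 | intermediate
33 | (2S,5S,6S,7R,8S)-2-hydroxy-2,5-epoxy-8-(tigloyloxy)germacra-4(15),10(14),11(13)-trien-12,6-olide (CNP0307443.2) | C=C1C[C@H](OC(=O)/C(C)=C/C)[C@H]2C(=C)C(=O)O[C@@H]2[C@H]2O[C@@](O)(C1)CC2=C | target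

**Totals**
Total step count: 20. Longest linear sequence: 16 steps (steps 1, 2, 4–8, 12–20, from 1 to 33).

**Three steps most likely to fail**

Step 12 (Barbier union). The risks are isomerisation of aldehyde 19 and the wrong configuration at C8 if the reaction leaves the chair pathway. Fallback: setting out from 13 and 19, the coupling is run to whichever C8 diastereomer it favours. If that is the (1R)-carbinol epimer of 21 F1, it is esterified under Mitsunobu conditions (tiglic acid, PPh3, DIAD, toluene, 0 °C), which inverts C8 and installs the ester in one operation. The route is rejoined at 23.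

Step 18 (10-membered ring closure). The risks are oligomerisation, transannular strain and the enolisable β,γ-unsaturated aldehyde under chromium conditions. Fallback: setting out from 27, the allylic bromide is stannylated with hexabutylditin and catalytic Pd(PPh3)4 to give the allylstannane alcohol F2. Buffered Dess–Martin oxidation then gives the stannyl aldehyde F3. This is cyclised by a Lewis-acid-promoted SE2' allylstannane–aldehyde addition (BF3·OEt2, CH2Cl2, −78 °C, high dilution), a closed-shell open-transition-state process instead of the chromium Barbier. The route is rejoined at 30.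

Step 19 (oxidation to the ketone flanked by two β,γ-alkenes). The risk is alkene migration into conjugation before the ketone is masked. Fallback: setting out from 30, the silyl ether is removed first (HF·pyridine) to give the 2,5-diol F4. The unhindered C2 carbinol is then oxidised selectively over the hindered allylic C5 carbinol with TEMPO (cat.) and PhI(OAc)2 in CH2Cl2. The C5 hydroxyl traps the nascent ketone 32 at once as the hemiketal, so the free ketone is never handled, and the route is rejoined at 33.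

**Further compounds**
F1 | step 12 | (4R,5S)-4-[(1R)-1-hydroxy-5-[(4-methoxybenzyl)oxy]-3-methylenepentyl]-5-[(1S)-1-[(TBS)oxy]-2-{[(TBS)oxy]methyl}prop-2-en-1-yl]-3-methylenedihydrofuran-2(3H)-one (C8 epimer of 21) | C=C(CCOCc1ccc(OC)cc1)C[C@@H](O)[C@H]1C(=C)C(=O)O[C@@H]1[C@@H](O[Si](C)(C)C(C)(C)C)C(=C)CO[Si](C)(C)C(C)(C)C
F2 | step 18 | allylstannane alcohol (27 with CH2SnBu3 in place of CH2Br) | C=C(CCO)C[C@H](OC(=O)/C(C)=C/C)[C@H]1C(=C)C(=O)O[C@@H]1[C@@H](O[Si](C)(C)C(C)(C)C)C(=C)C[Sn](CCCC)(CCCC)CCCC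
F3 | step 18 | stannyl aldehyde (C2 aldehyde of F2) | C=C(CC=O)C[C@H](OC(=O)/C(C)=C/C)[C@H]1C(=C)C(=O)O[C@@H]1[C@@H](O[Si](C)(C)C(C)(C)C)C(=C)C[Sn](CCCC)(CCCC)CCCC
F4 | step 19 | (5S,6S,7R,8S)-2,5-dihydroxy-8-(tigloyloxy)germacra-4(15),10(14),11(13)-trien-12,6-olide, C2 epimer mixture | C=C1C[C@H](OC(=O)/C(C)=C/C)[C@H]2C(=C)C(=O)O[C@@H]2[C@@H](O)C(=C)CC(O)C1
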